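The oxolane ring (O1, C2–C5) is cut at C4–C5. (S)-Malic acid supplies C2 with O1 and the side-arm carbons. Pentanal supplies C5 and the butyl chain. The two pieces are joined first through oxygen, as an acetal, and only then through carbon. A Petasis–Ferrier rearrangement forms C4–C5, closes the ring and sets C5 cis to C2 in one operation, from either acetal epimer. Its precursor is a 2-butyl-4-methylidene-1,3-dioxolane with a 2-(silyloxy)ethyl group on the malate carbon. It is reached in four steps because pentanal itself differentiates the two carboxyl groups. The surplus C3 oxygen is then removed by radical deoxygenation.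

Key step: step 5

Remarks on the chemistry:
- Target numbering is O1, C2 (oxoalkyl arm), C3, C4, C5 (butyl). The SMILES decodes to (2R,5R), which is cis. (S)-Malic acid gives this C2 with all four bonds retained; the descriptor changes only because the CIP priorities change.
- The dioxolanones and the enol acetal are drawn as the cis acetal epimer expected to dominate. The trans epimer is not removed, because the acetal carbon becomes planar in the key step.
- The oxolan-3-ol and its thionocarbonate are drawn as the expected all-cis C3 epimer. C3 becomes CH2 later, so its configuration has no consequence.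
- TBDPS is kept on the arm because it is bulky and weakly Lewis basic, so it cannot chelate aluminium to O1.

Step 1
Reactants: 1 (S)-malic acid; 2 pentanal
Product: 3 2-[(2S,4S)-2-butyl-5-oxo-1,3-dioxolan-4-yl]acetic acid
Conditions: p-TsOH·H2O (cat.), cyclohexane, Dean–Stark, reflux
Reagents that add atoms: none
Why: Acid-catalysed acetalisation with azeotropic water removal, in which the α-hydroxy acid unit closes the five-membered dioxolanone in preference to the six-membered dioxanone under equilibrating conditions, the carbinol C–O bond is never broken so the (S) centre is retained, and the new acetal centre (cis favoured) is erased again in step 5.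

Step 2
Reactants: 3 2-[(2S,4S)-2-butyl-5-oxo-1,3-dioxolan-4-yl]acetic acid
Product: 4 (2S,5S)-2-butyl-5-(2-hydroxyethyl)-1,3-dioxolan-4-one
Conditions: BH3·THF, THF, 0 °C to rt; MeOH quench; used crude
Reagents that add atoms: none
Why: Chemoselective borane reduction, in which the electrophilic hydride consumes the free carboxylic acid through an acyloxyborane much faster than it attacks the lactone-type carbonyl, as is well established for the corresponding malic acid acetonide, and no stereocentre is touched.

Step 3
Reactants: 4 (2S,5S)-2-butyl-5-(2-hydroxyethyl)-1,3-dioxolan-4-one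
Product: 5 (2S,5S)-2-butyl-5-{2-[(tert-butyldiphenylsilyl)oxy]ethyl}-1,3-dioxolan-4-one
Conditions: TBDPSCl, imidazole, CH2Cl2, 0 °C to rt
Reagents that add atoms: tert-butyl(chloro)diphenylsilane, CC(C)(C)[Si](Cl)(c1ccccc1)c1ccccc1
Why: Imidazole-promoted silylation of a primary alcohol, run at once on the crude alcohol so that the hydroxyl is capped before it can attack the dioxolanone carbonyl.

Step 4
Reactants: 5 (2S,5S)-2-butyl-5-{2-[(tert-butyldiphenylsilyl)oxy]ethyl}-1,3-dioxolan-4-one
Product: 6 (2S,5S)-2-butyl-5-{2-[(tert-butyldiphenylsilyl)oxy]ethyl}-4-methylidene-1,3-dioxolane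
Conditions: Cp2TiMe2, toluene, 70 °C, dark; hexane, filtration through basic Al2O3
Reagents that add atoms: Cp2TiMe2, C[Ti](C)(C1C=CC=C1)C1C=CC=C1
Why: Petasis methylenation, in which thermolysis of Cp2TiMe2 gives Cp2Ti=CH2, which adds [2+2] to the lactone carbonyl and cycloreverts to the exocyclic enol ether under non-acidic and essentially non-basic conditions that leave the acetal, the silyl ether and the α-stereocentre intact.

Step 5
Reactants: 6 (2S,5S)-2-butyl-5-{2-[(tert-butyldiphenylsilyl)oxy]ethyl}-4-methylidene-1,3-dioxolane
Product: 8 (2S,3S,5R)-5-butyl-2-{2-[(tert-butyldiphenylsilyl)oxy]ethyl}oxolan-3-ol, via oxolan-3-one 7 (not isolated)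
Conditions: iBu3Al (excess), toluene, −78 °C to rt; aq. potassium sodium tartrate
Reagents that add atoms: none
Why: iBu3Al binds the enol-ether oxygen of the dioxolane and cleaves its bond to the acetal carbon, giving an aluminium enolate that stays tied through the malate carbon to the oxocarbenium ion O1=C5(H)Bu, and the enolate methylene (future C4) then bonds to C5. This is the Petasis–Ferrier rearrangement in its known five-membered form, established on this class of 4-methylidene-1,3-dioxolanes derived from α-hydroxy acids. The oxolane closes in a 5-(enolendo)-endo-trig mode, which is formally unfavourable but feasible because the cation is very electrophilic and is held next to the enolate. C5 is controlled by C2: in the envelope transition state the butyl group and the silyloxyethyl arm both sit pseudo-equatorial, which places them cis, and because the acetal carbon becomes planar both epimers of 6 funnel into one product while C2 is never ionised. The step needs cleavage at the enol-ether oxygen rather than at O1, and C–C bond formation ahead of hydride transfer to the cation; the first is secured by the enolate being the better leaving group and by the non-chelating TBDPS ether, the second by the intramolecular trap at low temperature. The aluminium-bound ketone 7 is then reduced in the flask by β-hydride transfer from an isobutyl group (Meerwein–Ponndorf-type, from the face opposite the two substituents, which sets C3), so neither enolisation at C2 nor retro-oxa-Michael opening at C5 can erode the stereochemistry.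

Step 6
Reactants: 8 (2S,3S,5R)-5-butyl-2-{2-[(tert-butyldiphenylsilyl)oxy]ethyl}oxolan-3-ol
Product: 9 O-[(2S,3S,5R)-5-butyl-2-{2-[(tert-butyldiphenylsilyl)oxy]ethyl}oxolan-3-yl] O-phenyl carbonothioate
Conditions: PhOC(S)Cl, pyridine, DMAP (cat.), CH2Cl2, 0 °C to rt
Reagents that add atoms: O-phenyl chlorothionoformate, ClC(=S)Oc1ccccc1
Why: DMAP-catalysed acylation of the secondary alcohol with an aryl chlorothionoformate gives the radical precursor under weakly basic conditions that exclude silyl migration and leave the C3–O bond and all stereocentres untouched.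

Step 7
Reactants: 9 O-[(2S,3S,5R)-5-butyl-2-{2-[(tert-butyldiphenylsilyl)oxy]ethyl}oxolan-3-yl] O-phenyl carbonothioate
Product: 10 tert-butyl{2-[(2R,5R)-5-butyloxolan-2-yl]ethoxy}diphenylsilane
Conditions: Bu3SnH, AIBN (cat.), toluene, 90 °C
Reagents that add atoms: none
Why: Barton–McCombie deoxygenation, in which the stannyl radical adds to C=S, the released secondary C3 radical takes hydrogen from Bu3SnH, the ring stays closed because ether oxygens are poor radical leaving groups, and both C3 epimers converge with C2 and C5 unaffected.

Step 8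
Reactants: 10 tert-butyl{2-[(2R,5R)-5-butyloxolan-2-yl]ethoxy}diphenylsilane
Product: 11 2-[(2R,5R)-5-butyloxolan-2-yl]ethan-1-ol
Conditions: TBAF, THF, rt
Reagents that add atoms: none
Why: Fluoride-driven desilylation frees the primary alcohol, and the dialkyl oxolane offers no base-sensitive site.

Step 9
Reactants: 11 2-[(2R,5R)-5-butyloxolan-2-yl]ethan-1-ol
Product: 12 2-[(2R,5R)-5-butyloxolan-2-yl]acetaldehyde
Conditions: Dess–Martin periodinane, CH2Cl2, 0 °C to rt
Reagents that add atoms: none
Why: Dess–Martin oxidation stops at the aldehyde and runs without base, so the β-alkoxy aldehyde is not exposed to conditions for retro-oxa-Michael ring opening that would scramble C2.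

Step 10
Reactants: 12 2-[(2R,5R)-5-butyloxolan-2-yl]acetaldehyde; 13 1-bromotetradecane
Product: 15 1-[(2R,5R)-5-butyloxolan-2-yl]hexadecan-2-ol (both carbinol epimers), via tetradecylmagnesium bromide 14 (not isolated)
Conditions: 13, Mg, I2 (cat.), THF, 40 °C; then 12, THF, −78 to 0 °C; aqueous work-up
Reagents that add atoms: none
Why: Grignard formation and 1,2-addition to the aldehyde at low temperature attaches the C14 chain, and the new carbinol centre forms unselectively, which does not matter because it is oxidised in step 11.

Step 11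
Reactants: 15 1-[(2R,5R)-5-butyloxolan-2-yl]hexadecan-2-ol
Product: 16 1-[(2R,5R)-5-butyloxolan-2-yl]hexadecan-2-one (target)
Conditions: Dess–Martin periodinane, CH2Cl2, 0 °C to rt
Reagents that add atoms: none
Why: Dess–Martin oxidation of the secondary alcohol under neutral conditions gives the β-alkoxy ketone without enolisation-driven ring opening, so the cis (2R,5R) relationship is retained.

Compound list
1 | (S)-malic acid | OC(=O)C[C@H](O)C(=O)O | starting material
2 | pentanal | CCCCC=O | starting material
3 | 2-[(2S,4S)-2-butyl-5-oxo-1,3-dioxolan-4-yl]acetic acid | OC(=O)C[C@H]1C(=O)O[C@@H](CCCC)O1 | intermediate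
4 | (2S,5S)-2-butyl-5-(2-hydroxyethyl)-1,3-dioxolan-4-one | OCC[C@H]1C(=O)O[C@@H](CCCC)O1 | intermediate
5 | (2S,5S)-2-butyl-5-{2-[(tert-butyldiphenylsilyl)oxy]ethyl}-1,3-dioxolan-4-one | CC(C)(C)[Si](c1ccccc1)(c1ccccc1)OCC[C@H]1C(=O)O[C@@H](CCCC)O1 | intermediate
6 | (2S,5S)-2-butyl-5-{2-[(tert-butyldiphenylsilyl)oxy]ethyl}-4-methylidene-1,3-dioxolane | CC(C)(C)[Si](c1ccccc1)(c1ccccc1)OCC[C@H]1C(=C)O[C@@H](CCCC)O1 | intermediate
7 | (2S,5R)-5-butyl-2-{2-[(tert-butyldiphenylsilyl)oxy]ethyl}oxolan-3-one (aluminium-bound in the flask) | CC(C)(C)[Si](c1ccccc1)(c1ccccc1)OCC[C@H]1C(=O)C[C@@H](CCCC)O1 | intermediate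
8 | (2S,3S,5R)-5-butyl-2-{2-[(tert-butyldiphenylsilyl)oxy]ethyl}oxolan-3-ol | CC(C)(C)[Si](c1ccccc1)(c1ccccc1)OCC[C@H]1[C@@H](O)C[C@@H](CCCC)O1 | intermediate
9 | O-[(2S,3S,5R)-5-butyl-2-{2-[(tert-butyldiphenylsilyl)oxy]ethyl}oxolan-3-yl] O-phenyl carbonothioate | CC(C)(C)[Si](c1ccccc1)(c1ccccc1)OCC[C@H]1[C@@H](OC(=S)Oc2ccccc2)C[C@@H](CCCC)O1 | intermediate
10 | tert-butyl{2-[(2R,5R)-5-butyloxolan-2-yl]ethoxy}diphenylsilane | CC(C)(C)[Si](c1ccccc1)(c1ccccc1)OCC[C@H]1CC[C@@H](CCCC)O1 | intermediate
11 | 2-[(2R,5R)-5-butyloxolan-2-yl]ethan-1-ol | OCC[C@H]1CC[C@@H](CCCC)O1 | intermediate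
12 | 2-[(2R,5R)-5-butyloxolan-2-yl]acetaldehyde | O=CC[C@H]1CC[C@@H](CCCC)O1 | intermediate
13 | 1-bromotetradecane | CCCCCCCCCCCCCCBr | starting material
14 | tetradecylmagnesium bromide | CCCCCCCCCCCCCC[Mg]Br | intermediate
15 | 1-[(2R,5R)-5-butyloxolan-2-yl]hexadecan-2-ol (carbinol epimers) | CCCCCCCCCCCCCCC(O)C[C@H]1CC[C@@H](CCCC)O1 | intermediate
16 | 1-[(2R,5R)-5-butyloxolan-2-yl]hexadecan-2-one | CCCCCCCCCCCCCCC(=O)C[C@H]1CC[C@@H](CCCC)O1 | target

Total step count: 11. Longest linear sequence: 11 steps, from 1 to 16; the organomagnesium reagent is made within step 10.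

Steps most likely to fail

Step 5. Two things may go wrong. Hydride may pass from an isobutyl group to the oxocarbenium carbon before the C–C bond forms, which opens the acetal reductively. The strained 5-endo closure may also discriminate poorly between the two faces of the cation.
- The fallback sets out from 5 and comes back at 10. It sets C5 by hydride addition instead of carbon addition.
- LiBH4 in THF reduces the lactone and releases the aldehyde, giving (2S)-4-[(tert-butyldiphenylsilyl)oxy]butane-1,2-diol F1.
- NaH and N-tosylimidazole in THF take it through the primary sulfonate (2S)-4-[(tert-butyldiphenylsilyl)oxy]-2-hydroxybutyl 4-methylbenzenesulfonate F2 to tert-butyl{2-[(2S)-oxiran-2-yl]ethoxy}diphenylsilane F3. The C–O bond of the stereocentre is untouched.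
- Hex-1-ynyllithium (hex-1-yne, nBuLi) with BF3·OEt2 at −78 °C opens the epoxide at its CH2 end to (3R)-1-[(tert-butyldiphenylsilyl)oxy]dec-5-yn-3-ol F4.
- Ph3PAuCl/AgBF4 with catalytic p-TsOH in MeOH brings about 5-endo-dig cyclisation and methanol addition to (5R)-2-butyl-5-{2-[(tert-butyldiphenylsilyl)oxy]ethyl}-2-methoxyoxolane F5.
- Et3SiH with BF3·OEt2 in CH2Cl2 at −78 °C reduces the derived cyclic oxocarbenium ion. Hydride should arrive mainly anti to the arm and so favour the cis isomer 10. Any trans isomer would be separated by chromatography.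

Step 4. Carbonyl methylenation may be slow or incomplete. The acid-labile exocyclic enol acetal may also be lost by hydrolysis, or by migration of the double bond into the ring, while the titanium residues are being removed.
- The fallback sets out from 5 and comes back at 6. It uses a metal-free modified Julia olefination of the lactone carbonyl.
- 2-(Methylsulfonyl)-1,3-benzothiazole is deprotonated with LiN(SiMe3)2 in THF at −78 °C and added to 5. This gives (2S,5S)-4-[(1,3-benzothiazol-2-ylsulfonyl)methyl]-2-butyl-5-{2-[(tert-butyldiphenylsilyl)oxy]ethyl}-1,3-dioxolan-4-ol F6.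
- DBU in THF at rt then triggers the Smiles rearrangement and elimination to the enol ether.
- The by-products are removed by basic aqueous extraction, so 6 can enter step 5 without chromatography.

Step 2. The liberated primary hydroxyl may attack the dioxolanone carbonyl during quench or concentration. This is a translactonisation with loss of the aldehyde, and it would occur before the silyl group is in place.
- The fallback sets out from 3 and comes back at 5. It accepts the acyl migration and builds the acetal last.
- 3 is reduced as in step 2, and the crude 4 is stirred with catalytic p-TsOH in CH2Cl2. All material then converges on (3S)-3-hydroxyoxolan-2-one F7.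
- One equivalent of NaOH in aqueous MeOH opens it to sodium (2S)-2,4-dihydroxybutanoate F8.
- TBDPSCl and imidazole in DMF silylate the primary hydroxyl selectively. Mild acidification gives (2S)-4-[(tert-butyldiphenylsilyl)oxy]-2-hydroxybutanoic acid F9.
- F9 is condensed with 2 (catalytic p-TsOH, cyclohexane, Dean–Stark) to give 5.

Further compounds
F1 | step 5 | (2S)-4-[(tert-butyldiphenylsilyl)oxy]butane-1,2-diol | CC(C)(C)[Si](c1ccccc1)(c1ccccc1)OCC[C@H](O)CO
F2 | step 5 | (2S)-4-[(tert-butyldiphenylsilyl)oxy]-2-hydroxybutyl 4-methylbenzenesulfonate | CC(C)(C)[Si](c1ccccc1)(c1ccccc1)OCC[C@H](O)COS(=O)(=O)c1ccc(C)cc1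
F3 | step 5 | tert-butyl{2-[(2S)-oxiran-2-yl]ethoxy}diphenylsilane | CC(C)(C)[Si](c1ccccc1)(c1ccccc1)OCC[C@H]1CO1
F4 | step 5 | (3R)-1-[(tert-butyldiphenylsilyl)oxy]dec-5-yn-3-ol | CC(C)(C)[Si](c1ccccc1)(c1ccccc1)OCC[C@H](O)CC#CCCCC
F5 | step 5 | (5R)-2-butyl-5-{2-[(tert-butyldiphenylsilyl)oxy]ethyl}-2-methoxyoxolane (ketal epimers) | CC(C)(C)[Si](c1ccccc1)(c1ccccc1)OCC[C@H]1CCC(CCCC)(OC)O1
F6 | step 4 | (2S,5S)-4-[(1,3-benzothiazol-2-ylsulfonyl)methyl]-2-butyl-5-{2-[(tert-butyldiphenylsilyl)oxy]ethyl}-1,3-dioxolan-4-ol (C4 epimers) | CC(C)(C)[Si](c1ccccc1)(c1ccccc1)OCC[C@H]1C(O)(CS(=O)(=O)c2nc3ccccc3s2)O[C@@H](CCCC)O1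
F7 | step 2 | (3S)-3-hydroxyoxolan-2-one | O[C@H]1CCOC1=O
F8 | step 2 | sodium (2S)-2,4-dihydroxybutanoate | OCC[C@H](O)C(=O)[O-].[Na+]
F9 | step 2 | (2S)-4-[(tert-butyldiphenylsilyl)oxy]-2-hydroxybutanoic acid | CC(C)(C)[Si](c1ccccc1)(c1ccccc1)OCC[C@H](O)C(=O)O
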